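## Retrosynthetic overview

1. The target is disconnected last at the C12 ester: a core diol plus nonadecanoic acid, the acid being built as C8 + C6 + C5 (acetylide alkylation, Cu-catalysed sp3–sp3 coupling, hydrogenation).
2. The tetrahydrofuran is the last ring formed: the C11–O bond comes from a Pd-catalysed asymmetric allylic etherification of a dienyl epoxide, itself made from the lactone carbonyl, LiCH2Cl and a dienyllithium (Takai iodide from prenal).
3. The nine-membered ring is formed second: the C1–C2 bond comes from a Ru-catalysed intramolecular alkene–alkyne coupling of an alkynyl lactone carrying an allyl carbinol chain.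
4. The enyne comes from trans-alkylation of (R)-4-ethynylbutyrolactone (lactone ring present first; Rh-catalysed asymmetric vinyl addition to butenolide, then vinyl to ethynyl) with an iodide whose carbinol centre is set by Zr-catalysed carboalumination, Sharpless epoxidation and Red-Al opening.

Assumption: the SMILES is read literally, so the ester is a nonadecanoate (C19 acyl) and the configuration is (3Z,5S,8S,9R,11R) in the locants below.

Locants used in names: C1 = ring carbon bearing the exocyclic CH2; C2 = ring CH2; C3=C4 = ring alkene; C5 = C(CH3)(O); C6, C7 = ring CH2; C8, C9 = ring-fusion CH (C8 bonded to C11, C9 to C10); C10 = ring OCH2; C11 = quaternary O–C; C12 = CH2O on C11; C13–C16 = dienyl chain on C11.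

## Route

Step 1
Reactants: 1 furan-2(5H)-one; 2 potassium vinyltrifluoroborate
Product: 3 (4R)-4-ethenyloxolan-2-one
Conditions: [Rh(cod)(OH)]2 (2.5 mol%), (R)-BINAP (6 mol%), dioxane/H2O 10:1, 60 °C
Reagents that add atoms: none
Why: Hayashi–Miyaura Rh-catalysed asymmetric 1,4-addition, in which the (R)-BINAP–Rh–vinyl species inserts the butenolide C=C on one enantioface (sense assigned by analogy with aryl and alkenyl additions to cyclic enoates) and sets C9 as R.

Step 2
Reactants: 3 (4R)-4-ethenyloxolan-2-one
Product: 4 (4S)-4-(1,2-dibromoethyl)oxolan-2-one (both CHBr epimers)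
Conditions: Br2 (1.05 equiv), CH2Cl2, −78 °C
Reagents that add atoms: bromine BrBr
Why: Electrophilic anti-bromination of the only alkene; the ring stereocentre is untouched (its descriptor changes by CIP priority only) and the new CHBr centre disappears in step 3.

Step 3
Reactants: 4 (4S)-4-(1,2-dibromoethyl)oxolan-2-one
Product: 6 (4R)-4-ethynyloxolan-2-one, via bromoalkene 5 (not isolated)
Conditions: TBAF·3H2O (5 equiv), DMF, 60 °C; then 1 M HCl
Reagents that add atoms: none
Why: Fluoride-mediated double dehydrobromination (two E2 eliminations) converts the vic-dibromide into the terminal alkyne under conditions the lactone survives (the acidic work-up recloses any hydroxy acid), and C9 has no acidifying group so it keeps its configuration.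

Step 4
Reactants: 7 pent-1-en-4-yne
Product: 10 (2E)-3-methylhexa-2,5-dien-1-ol, via alkenylalane 8 (not isolated), via alanate 9 (not isolated)
Conditions: Me3Al (2 equiv), Cp2ZrCl2 (20 mol%), CH2Cl2, 0 °C → rt; n-BuLi, THF, −78 °C; (CH2O)n, rt; 3 M HCl
Reagents that add atoms: trimethylaluminium C[Al](C)C; paraformaldehyde (as formaldehyde) C=O
Why: Negishi Zr-catalysed carboalumination adds CH3 and Al syn across the terminal alkyne only, and the alkenyl alanate is hydroxymethylated with retention to give the E-trisubstituted allylic alcohol.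

Step 5
Reactants: 10 (2E)-3-methylhexa-2,5-dien-1-ol
Product: 11 [(2R,3R)-3-methyl-3-(prop-2-en-1-yl)oxiran-2-yl]methanol
Conditions: Ti(OiPr)4 (10 mol%), D-(−)-diethyl tartrate (12 mol%), t-BuOOH, 4 Å MS, CH2Cl2, −20 °C
Reagents that add atoms: tert-butyl hydroperoxide CC(C)(C)OO
Why: Sharpless asymmetric epoxidation; the Ti/D-(−)-tartrate complex epoxidises only the allylic-alcohol alkene, from the face opposite to the one L-(+)-tartrate uses on geraniol-type substrates, which sets the future C5 centre.

Step 6
Reactants: 11 [(2R,3R)-3-methyl-3-(prop-2-en-1-yl)oxiran-2-yl]methanol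
Product: 12 (3R)-3-methylhex-5-ene-1,3-diol
Conditions: Red-Al, THF, 0 °C → rt; H2O/NaOH work-up
Reagents that add atoms: none
Why: Alkoxide-directed hydride delivery (Red-Al opening of a 2,3-epoxy alcohol) attacks C2 to give the 1,3-diol; the tertiary C–O bond is not broken, so the stereocentre is retained.

Step 7
Reactants: 12 (3R)-3-methylhex-5-ene-1,3-diol
Product: 13 (3R)-1-iodo-3-methylhex-5-en-3-ol
Conditions: I2, PPh3, imidazole, CH2Cl2, 0 °C
Reagents that add atoms: iodine II
Why: Appel-type (Garegg–Samuelsson) iodination converts only the primary alcohol, the tertiary one being too hindered to form the oxyphosphonium.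

Step 8
Reactants: 13 (3R)-1-iodo-3-methylhex-5-en-3-ol
Product: 14 triethyl{[(3R)-1-iodo-3-methylhex-5-en-3-yl]oxy}silane
Conditions: TESOTf, 2,6-lutidine, CH2Cl2, −78 → 0 °C
Reagents that add atoms: triethylsilyl trifluoromethanesulfonate CC[Si](CC)(CC)OS(=O)(=O)C(F)(F)F
Why: Silyl triflate silylation of a hindered tertiary alcohol; no stereocentre is affected.

Step 9
Reactants: 6 (4R)-4-ethynyloxolan-2-one; 14 triethyl{[(3R)-1-iodo-3-methylhex-5-en-3-yl]oxy}silane
Product: 16 (3S,4R)-4-ethynyl-3-[(3S)-3-methyl-3-(triethylsilyloxy)hex-5-en-1-yl]oxolan-2-one, via dilithio dianion 15 (not isolated)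
Conditions: LDA (2.1 equiv), THF, −78 °C; 14, DMPU, −78 → −30 °C; AcOH quench
Reagents that add atoms: none
Why: Lactone enolate alkylation in which the second equivalent of base parks the alkyne as its unreactive lithium acetylide and the iodide approaches the enolate anti to the C4 substituent, setting C8 (S) trans to C9; minor diastereomers arising from imperfect ee in steps 1 and 5 are separated here.

Step 10
Reactants: 16 (3S,4R)-4-ethynyl-3-[(3S)-3-methyl-3-(triethylsilyloxy)hex-5-en-1-yl]oxolan-2-one
Product: 17 (3Z,5S,8S,9R)-cyclononadiene-fused γ-lactone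
Conditions: [CpRu(MeCN)3]PF6 (10 mol%), acetone, 2 mM, 25 → 50 °C, slow addition of 16
Reagents that add atoms: none
Why: Proposed new method: a Ru(II)-catalysed intramolecular alkene–alkyne (Alder-ene type) coupling used to close a nine-membered carbocycle, in which the terminal alkyne and the allyl C=C bind CpRu+, oxidative cyclisation gives a ruthenacyclopentene with C1–C2 bond formation at the internal alkyne carbon (branched mode), syn β-hydride elimination of an allylic C4–H and C–H reductive elimination then deliver the 1-methylidene/3-ene skipped diene in one atom-economical step, the nine-membered tether allowing only a cisoid C2–C3–C4–C5 arrangement in the β-H elimination so that the ring alkene should be Z while C5, C8 and C9 are untouched; the closest known chemistry is the Trost CpRu alkene–alkyne coupling, established intermolecularly, in macrocyclisations and in enyne cycloisomerisations to five- to seven-membered rings but not for a nine-membered carbocycle.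

Step 11
Reactants: 17 (3Z,5S,8S,9R)-cyclononadiene-fused γ-lactone
Product: 18 (3Z,5S,8S,9R)-C11-chloromethyl lactol (anomer mixture)
Conditions: ICH2Cl (1.5 equiv), MeLi·LiBr (1.4 equiv), THF/Et2O, −78 °C; AcOH quench at −78 °C
Reagents that add atoms: chloroiodomethane ClCI
Why: Carbenoid homologation in which chloromethyllithium, generated in the presence of the lactone, adds once to the carbonyl because the lithium hemiketal is stable at −78 °C; C8 and C9 are not touched.

Step 12
Reactants: 19 3-methylbut-2-enal
Product: 20 (1E)-1-iodo-4-methylpenta-1,3-diene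
Conditions: CrCl2 (6 equiv), CHI3 (2 equiv), THF/dioxane, 0 °C, dark
Reagents that add atoms: iodoform IC(I)I
Why: Takai olefination, in which the gem-dichromium iodocarbenoid adds to the aldehyde and eliminates to give the E-vinyl iodide.

Step 13
Reactants: 18 (3Z,5S,8S,9R)-C11-chloromethyl lactol; 20 (1E)-1-iodo-4-methylpenta-1,3-diene
Product: 23 (3Z,5S,8S,9R)-dienyl epoxy alcohol (C11 epimer mixture), via dienyllithium 21 (not isolated), via chlorohydrin 22 (not isolated)
Conditions: 20 (2.6 equiv), t-BuLi (5.2 equiv), Et2O, −78 °C; 18 in THF, −78 °C → rt; H2O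
Reagents that add atoms: none
Why: Iodine–lithium exchange keeps the E geometry, the alkenyllithium adds 1,2 to the ring-opened α-chloro ketone form of the lactol, and the tertiary alkoxide displaces chloride (halohydrin ring closure) to give the dienyl epoxide; the C11 configuration is not controlled here and need not be, because both epimers converge in step 14.

Step 14
Reactants: 23 (3Z,5S,8S,9R)-dienyl epoxy alcohol
Product: 24 (3Z,5S,8S,9R,11R)-C5-O-triethylsilyl tetrahydrofuran alcohol
Conditions: Pd2(dba)3·CHCl3 (2.5 mol%), (R,R)-DACH-phenyl Trost ligand (7.5 mol%), Et3B (5 mol%), CH2Cl2, rt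
Reagents that add atoms: none
Why: Pd-catalysed asymmetric allylic etherification (Trost-type dynamic kinetic asymmetric transformation of 2-substituted alkenyl oxiranes), in which Pd(0) ionises either epoxide epimer to the same C12-alkoxide/π-dienyl-Pd pair, the diastereomeric complexes equilibrate by π–σ–π through the CMe2 terminus, and boron-templated 5-exo attack of the C10 hydroxyl on C11 under ligand control sets C11 as R (sense assigned by analogy with isoprene monoepoxide etherifications) while the syn-allyl keeps C13=C14 E.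

Step 15
Reactants: 24 (3Z,5S,8S,9R,11R)-C5-O-triethylsilyl tetrahydrofuran alcohol
Product: 25 (3Z,5S,8S,9R,11R)-core diol
Conditions: TBAF (1.5 equiv), THF, 0 °C → rt
Reagents that add atoms: none
Why: Fluoride cleavage of the tertiary triethylsilyl ether; the basic conditions avoid ionisation of the tertiary allylic C5–O and dienylic C11–O bonds, so no stereocentre is at risk.

Step 16
Reactants: 26 oct-1-yne; 27 1,6-dibromohexane
Product: 29 1-bromotetradec-7-yne, via lithium octynide 28 (not isolated)
Conditions: n-BuLi, THF, −78 °C; 27 (3 equiv), DMPU, −78 °C → rt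
Reagents that add atoms: none
Why: SN2 alkylation of a lithium acetylide, with excess dibromide suppressing double alkylation.

Step 17
Reactants: 29 1-bromotetradec-7-yne; 30 5-bromopentanoic acid
Product: 33 nonadec-12-ynoic acid, via Grignard reagent 31 (not isolated), via magnesium carboxylate 32 (not isolated)
Conditions: 29, Mg, THF → 31; 30, MeMgCl (1.0 equiv), THF, −20 °C → 32; Li2CuCl4 (3 mol%), THF/NMP, −20 → 0 °C; 1 M HCl
Reagents that add atoms: none
Why: Kochi-type Cu-catalysed sp3–sp3 Grignard cross-coupling at the primary bromide of the magnesium ω-bromocarboxylate; the carboxylate salt is inert and the internal alkyne is a spectator.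

Step 18
Reactants: 33 nonadec-12-ynoic acid
Product: 34 nonadecanoic acid
Conditions: H2 (1 atm), 10% Pd/C, EtOAc, rt
Reagents that add atoms: none
Why: Heterogeneous catalytic hydrogenation of the alkyne to the saturated chain.

Step 19
Reactants: 25 (3Z,5S,8S,9R,11R)-core diol; 34 nonadecanoic acid
Product: 35 target CNP0120482.1
Conditions: EDC·HCl (1.3 equiv), DMAP (0.3 equiv), CH2Cl2, 0 °C → rt
Reagents that add atoms: none
Why: Steglich-type carbodiimide esterification acylates only the primary C12 hydroxyl, the tertiary allylic C5 hydroxyl being unreactive, so all four stereocentres pass through unchanged.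

## Compound list

1 | furan-2(5H)-one | O=C1C=CCO1 | starting material
2 | potassium vinyltrifluoroborate | C=C[B-](F)(F)F.[K+] | starting material
3 | (4R)-4-ethenyloxolan-2-one | O=C1C[C@H](C=C)CO1 | intermediate
4 | (4S)-4-(1,2-dibromoethyl)oxolan-2-one, both CHBr epimers | O=C1C[C@H](C(Br)CBr)CO1 | intermediate
5 | (4S)-4-(1-bromoethenyl)oxolan-2-one, principal bromoalkene (with its 2-bromoethenyl regioisomer) | O=C1C[C@H](C(Br)=C)CO1 | intermediate
6 | (4R)-4-ethynyloxolan-2-one | O=C1C[C@H](C#C)CO1 | intermediate
7 | pent-1-en-4-yne | C=CCC#C | starting material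
8 | dimethyl[(1E)-2-methylpenta-1,4-dien-1-yl]alane | C=CC/C(C)=C/[Al](C)C | intermediate
9 | lithium butyl(dimethyl)[(1E)-2-methylpenta-1,4-dien-1-yl]alanate | [Li+].C=CC/C(C)=C/[Al-](C)(C)CCCC | intermediate
10 | (2E)-3-methylhexa-2,5-dien-1-ol | C=CC/C(C)=C/CO | intermediate
11 | [(2R,3R)-3-methyl-3-(prop-2-en-1-yl)oxiran-2-yl]methanol | OC[C@H]1O[C@]1(C)CC=C | intermediate
12 | (3R)-3-methylhex-5-ene-1,3-diol | OCC[C@](C)(O)CC=C | intermediate
13 | (3R)-1-iodo-3-methylhex-5-en-3-ol | ICC[C@](C)(O)CC=C | intermediate
14 | triethyl{[(3R)-1-iodo-3-methylhex-5-en-3-yl]oxy}silane | ICC[C@](C)(O[Si](CC)(CC)CC)CC=C | intermediate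
15 | dilithio dianion of 6 (lithium enolate and lithium acetylide) | [Li]OC1=C[C@H](C#C[Li])CO1 | intermediate
16 | (3S,4R)-4-ethynyl-3-[(3S)-3-methyl-3-(triethylsilyloxy)hex-5-en-1-yl]oxolan-2-one (side-chain centre has the geometry of 14; descriptor S by CIP priority change) | C=CC[C@@](C)(O[Si](CC)(CC)CC)CC[C@H]1[C@H](C#C)COC1=O | intermediate
17 | (3Z,5S,8S,9R)-5-methyl-1-methylidene-5-(triethylsilyloxy)cyclonon-3-ene trans-fused at C8/C9 to a γ-lactone (C11=O on C8, C10H2–O on C9) | C=C1C/C=C\[C@@](C)(O[Si](CC)(CC)CC)CC[C@H]2[C@H]1COC2=O | intermediate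
18 | lactol of 17: C11 bears OH and CH2Cl (anomer mixture, in equilibrium with the open C10-hydroxy chloromethyl ketone); (3Z,5S,8S,9R) | C=C1C/C=C\[C@@](C)(O[Si](CC)(CC)CC)CC[C@H]2[C@H]1COC2(O)CCl | intermediate
19 | 3-methylbut-2-enal | CC(C)=CC=O | starting material
20 | (1E)-1-iodo-4-methylpenta-1,3-diene | I/C=C/C=C(C)C | intermediate
21 | [(1E)-4-methylpenta-1,3-dien-1-yl]lithium | [Li]/C=C/C=C(C)C | intermediate
22 | open chlorohydrin (formed as its dilithium alkoxide): C8 bears C11(OH)(CH2Cl)[(1E)-4-methylpenta-1,3-dienyl], C9 bears CH2OH; C11 epimers | C=C1C/C=C\[C@@](C)(O[Si](CC)(CC)CC)CC[C@H](C(O)(CCl)/C=C/C=C(C)C)[C@H]1CO | intermediate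
23 | (3Z,5S,8S,9R)-cyclononadiene with CH2OH on C9 and a 2-[(1E)-4-methylpenta-1,3-dien-1-yl]oxiran-2-yl group on C8 (C11 epimers) | C=C1C/C=C\[C@@](C)(O[Si](CC)(CC)CC)CC[C@H](C2(CO2)/C=C/C=C(C)C)[C@H]1CO | intermediate
24 | (3Z,5S,8S,9R,11R)-tetrahydrofuran core: C11 bears CH2OH (C12) and the (1E)-4-methylpenta-1,3-dienyl group; C5–OSiEt3 | C=C1C/C=C\[C@@](C)(O[Si](CC)(CC)CC)CC[C@H]2[C@H]1CO[C@@]2(/C=C/C=C(C)C)CO | intermediate
25 | (3Z,5S,8S,9R,11R)-core diol (24 with free C5–OH) | C=C1C/C=C\[C@@](C)(O)CC[C@H]2[C@H]1CO[C@@]2(/C=C/C=C(C)C)CO | intermediate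
26 | oct-1-yne | C#CCCCCCC | starting material
27 | 1,6-dibromohexane | BrCCCCCCBr | starting material
28 | lithium oct-1-yn-1-ide | [Li]C#CCCCCCC | intermediate
29 | 1-bromotetradec-7-yne | BrCCCCCCC#CCCCCCC | intermediate
30 | 5-bromopentanoic acid | OC(=O)CCCCBr | starting material
31 | tetradec-7-yn-1-ylmagnesium bromide | Br[Mg]CCCCCCC#CCCCCCC | intermediate
32 | chloromagnesium 5-bromopentanoate | BrCCCCC(=O)O[Mg]Cl | intermediate
33 | nonadec-12-ynoic acid | OC(=O)CCCCCCCCCCC#CCCCCCC | intermediate
34 | nonadecanoic acid | OC(=O)CCCCCCCCCCCCCCCCCC | intermediate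
35 | CNP0120482.1, the C12 nonadecanoate of 25 | C=C1C/C=C\[C@@](C)(O)CC[C@H]2[C@H]1CO[C@@]2(/C=C/C=C(C)C)COC(=O)CCCCCCCCCCCCCCCCCC | target

## Step count and risk

Total step count: 19.
Longest linear sequence: 12 steps (4, 5, 6, 7, 8, 9, 10, 11, 13, 14, 15, 19), which is 12/19 of the total.

The three steps most likely to fail:

Step 10 (the proposed new Ru ring closure). It may give oligomers, the ten-membered linear-mode isomer or no cyclisation. The fallback is ring closure by ring-closing metathesis, using known reactions only; it sets out from 14 and comes back to the route at 17. The terminal allyl group of 14 is moved one position into the chain with H2-activated [Ir(cod)(PMePh2)2]PF6 (THF, rt; the quaternary carbinol carbon stops further migration) to give triethyl{[(3S,4E)-1-iodo-3-methylhex-4-en-3-yl]oxy}silane F1. Dianion 15, made from 6 as in step 9, is alkylated with it to give the propenyl alkynyl lactone F2. Markovnikov allylindation of the terminal alkyne (allyl bromide, In, THF, 60 °C) gives the penta-1,4-dien-2-yl lactone F3. Grubbs second-generation catalyst (CH2Cl2, 40 °C, 1 mM) then closes C3=C4 with loss of propene, the nine-membered ring allowing only the Z alkene, and the product is 17.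

Step 13 (two organolithium equivalents on an enolisable α-chloro ketone). Enolisation, C8 epimerisation or chloride displacement may compete. The fallback reverses the order in which C12 and C13 are attached; it sets out from 17, bypasses 18 and comes back at 23. Dienyllithium 21 (1.2 equiv, from 20 as in step 13) adds once to lactone 17 at −78 °C, the lithium hemiketal preventing double addition, to give the hydroxy dienone F4 (in equilibrium with its lactol). Corey–Chaykovsky epoxidation with dimethylsulfonium methylide (Me3S+ I−, KHMDS, 3 equiv, THF, 0 °C), which adds 1,2 to enones, then gives 23.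

Step 14 (Pd etherification of a dienyl epoxide with ligand control at C11). The π-dienyl intermediate may eliminate to trienes, or the ligand sense may be mismatched with the substrate; the antipodal ligand is the first check. The fallback builds the diene after the ring by a Heck coupling; it sets out from 18 and comes back at 24. Vinylmagnesium bromide (3 equiv, THF, −78 → 0 °C) adds to 18 to give the vinyl chlorohydrin F5, which K2CO3/MeOH closes to the vinyl epoxide F6, the 2-substituted 2-vinyloxirane class for which this Pd etherification is established. Pd2(dba)3/(R,R)-DACH-phenyl Trost ligand/Et3B (CH2Cl2, rt) cyclises it to the vinyl tetrahydrofuran alcohol F7. A Heck reaction with 1-bromo-2-methylprop-1-ene (Pd(OAc)2, P(o-tol)3, Ag2CO3, MeCN, 70 °C) then gives 24; C11 carries no hydrogen, so only the E-diene can form.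

Further compounds
F1 | step 10 | triethyl{[(3S,4E)-1-iodo-3-methylhex-4-en-3-yl]oxy}silane | ICC[C@](C)(O[Si](CC)(CC)CC)/C=C/C
F2 | step 10 | (3S,4R)-4-ethynyl-3-[(3S,4E)-3-methyl-3-(triethylsilyloxy)hex-4-en-1-yl]oxolan-2-one | C/C=C/[C@@](C)(O[Si](CC)(CC)CC)CC[C@H]1[C@H](C#C)COC1=O
F3 | step 10 | (3S,4R)-3-[(3S,4E)-3-methyl-3-(triethylsilyloxy)hex-4-en-1-yl]-4-(penta-1,4-dien-2-yl)oxolan-2-one | C/C=C/[C@@](C)(O[Si](CC)(CC)CC)CC[C@H]1[C@H](C(=C)CC=C)COC1=O
F4 | step 13 | (3Z,5S,8S,9R)-hydroxy dienone: C8 bears C11(=O)–[(1E)-4-methylpenta-1,3-dienyl], C9 bears CH2OH | C=C1C/C=C\[C@@](C)(O[Si](CC)(CC)CC)CC[C@H](C(=O)/C=C/C=C(C)C)[C@H]1CO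
F5 | step 14 | (3Z,5S,8S,9R)-vinyl chlorohydrin: C8 bears C11(OH)(CH2Cl)(CH=CH2), C9 bears CH2OH (C11 epimers) | C=C1C/C=C\[C@@](C)(O[Si](CC)(CC)CC)CC[C@H](C(O)(CCl)C=C)[C@H]1CO
F6 | step 14 | (3Z,5S,8S,9R)-vinyl epoxide: C8 bears a 2-ethenyloxiran-2-yl group, C9 bears CH2OH (C11 epimers) | C=C1C/C=C\[C@@](C)(O[Si](CC)(CC)CC)CC[C@H](C2(CO2)C=C)[C@H]1CO
F7 | step 14 | (3Z,5S,8S,9R,11R)-vinyl tetrahydrofuran alcohol: C11 bears CH2OH and CH=CH2; C5–OSiEt3 | C=C1C/C=C\[C@@](C)(O[Si](CC)(CC)CC)CC[C@H]2[C@H]1CO[C@@]2(C=C)CO
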